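The easy step comes first: target, once made, can go nowhere but on to the over-reaction products, so I ask how long each flask holds it warm.

in all of them: starting material 0.020 M; second substrate 10.0 mM; time 6.0 d

| charge | coupling partner | third substrate | temperature | remark |
|---|---|---|---|---|
| Friday's | 0.0600 M (fed, over 5.0 d) | 0.0400 M | 35 °C | all else is in the flask from the start; the feed brings no volume worth counting |
| Tuesday's | 0.0600 M | 0.0400 M (fed, over 5.0 d) |  | the addition at −5 °C, then warmed to 35 °C; the feed brings no volume worth counting |
| Wednesday's | 0.0600 M | 0.0400 M (in portions, 5, over 5.0 d) | 35 °C | first portion at the start, last at 5.0 d |
| Monday's | 0.0600 M | 0.0400 M |  | everything together at the start at −5 °C, warmed to 35 °C at 5.0 d |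
| Sunday's | 0.0600 M | 0.0400 M (fed, over 12 h) | 35 °C | all else is in the flask from the start; the feed brings no volume worth counting |
| Saturday's | 0.0600 M | 0.0400 M | 35 °C | everything together at the start |

    starting material + coupling partner → target (k1 = 1.73 /M/h, Ea1 = 84.0 kJ/mol)
    second substrate + coupling partner → second product (k2 = 1.65 /M/h, Ea2 = 60.0 kJ/mol)
    third substrate + coupling partner → third product (k3 = 1.81 /M/h, Ea3 = 60.0 kJ/mol)
    target → over-reaction product A (k4 = 0.0204 /h, Ea4 = 116 kJ/mol)
    target → over-reaction product B (k5 = 2.28 × 10⁻⁴ /h, Ea5 = 125 kJ/mol)
    (constants at 35 °C)

1. which flask leads in amount of target, in percent of the starting material charged ("all alike" within 1.5 percentage points) (Friday's / Tuesday's / Wednesday's / Monday's / Sunday's / Saturday's / all alike)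
2. how much target is there at the end, in percent of the starting material charged: Friday's
3. how much target is there at the end, in percent of the starting material charged: Tuesday's
4. how much target is there at the end, in percent of the starting material charged: Wednesday's
5. how much target is there at the end, in percent of the starting material charged: Monday's
6. how much target is there at the end, in percent of the starting material charged: Sunday's
7. how much target is there at the end, in percent of the starting material charged: Saturday's

- constants are those at 35 °C; use the activation energies for any other temperature

Target falls to the two over-reaction products with a summed rate constant of 0.0206 /h at 35 °C. One day at that temperature leaves 0.610 of it standing. I call this fraction the keep, and each further warm day multiplies by it again.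

In Saturday's the starting material has a half-life of 0.28 d at the charged concentrations, shorter than the 1.4 d of target. So I take target as made early and waiting from about that half-life to 6.0 d, and by my count 5.89% of it survives. The coupling partner is the limiting reagent, with 0.0600 M charged, less than the 0.0700 M of the substrates together. If the substrates share it in proportion, about 85.7% of the starting material reacts, so I expect 5.04% in Saturday's.

Holding back the third substrate, over 12 h in Sunday's or in 5 portions in Wednesday's, leaves more partner for the starting material. But target is still made early, so I put both flasks near 5.89%.

Feeding the partner over 5.0 d in Friday's is another matter. Partner reacts as it arrives, and the starting material takes 28.0% of it, a share that holds while the substrates fall together, since their constants are close. Dividing the rate of making by the loss constant removes time and gives a steady level of 34.0% of the charge. One more day at the keep brings Friday's to 20.7%.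

Monday's and Tuesday's spend 5.0 d at −5 °C. The loss has the higher activation energy, 116 kJ/mol against 84.0 kJ/mol for the making, so I count those days as free of waiting. Target made in the warm last day then keeps 0.610 or better, ten times the survival in Saturday's. I expect these two flasks to lead, and by hand I cannot part them.

The forecast names Tuesday's with 46%, then Monday's 44.4%, Friday's 24%, Wednesday's 7.5%, Sunday's 7.2% and Saturday's 7.1%, on the ground that “anything made early is lost”, and its Friday's and Saturday's stand above my 20.7% and 5.04%.

The simulation puts Tuesday's ahead with 46.0%, then Monday's 44.4%, Friday's 21.9%, Wednesday's 7.64%, Saturday's 7.20% and Sunday's 7.02%.

Of the steps taken away, the loss to over-reaction product A turns the gap between Tuesday's and Sunday's furthest: 39 percentage points becomes −21 points. Struck out of Sunday's, it leaves target at 86.1% instead of 7.02%, a survival of 8.15%, which equals the keep of 0.610 per day applied over 5.07 d. The neighbour flask, Sunday's read at 4.0 d, holds 16.9%; two more days at the keep give 6.29%, and Sunday's reads 7.02%.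

The numbers belong to no real substance, and the outcome is calculated.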